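**Retrosynthetic overview**
1. CJ-13,015 (14) ⇒ acid 13: the γ-lactone is closed last by an enantioselective benzylic C–H lactonisation, the chemical counterpart of the biosynthetic benzylic oxygenation/lactonisation of an alkylresorcylic acid; C3 is set here.
2. 13 ⇒ resorcylic acid 10: O-methylation, unmasking of a 2-methylfuran to the 1,4-diketone, ester cleavage.
3. 10 ⇒ acylpyrone 8: the benzene ring is made by polyketide-type ring opening to a 3,5,7-triketo acid and C2→C7 aldol aromatisation.
4. 8 ⇒ triacetic acid lactone 5 + acid 4; 4 ⇒ 2-methylfuran 1 + 11-bromoundecanoic acid 2.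
5. Ring order: benzene ring (step 3), then lactone (step 7).

Assumption: the stereocentre in the SMILES is read as (3S); the sense of induction in step 7 is unproven, so the tBu-BOX used is defined as the enantiomer that gives the (S)-lactone.

**Step 1**
Reactants: 1 2-methylfuran; 2 11-bromoundecanoic acid
Product: 4 11-(5-methylfuran-2-yl)undecanoic acid, via (5-methylfuran-2-yl)lithium 3 (not isolated)
Conditions: 1 (2.3 equiv), n-BuLi (2.2 equiv), THF, 0 °C; then 2, DMPU, −78 °C → rt; aq. HCl
Reagents that add atoms: n-butyllithium, [Li]CCCC (Li of 3 only; no reagent atom stays in 4)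
Why: C5-lithiation of 2-methylfuran is clean, one equivalent of 3 deprotonates the acid and the second displaces the primary bromide (SN2 alkylation of a heteroaryllithium) faster than it adds to the lithium carboxylate; the furan is a latent 1,4-diketone.

**Step 2**
Reactants: 4 11-(5-methylfuran-2-yl)undecanoic acid; 5 4-hydroxy-6-methyl-2H-pyran-2-one (triacetic acid lactone)
Product: 8 4-hydroxy-6-[12-(5-methylfuran-2-yl)-2-oxododecyl]-2H-pyran-2-one, via acyl imidazolide 6 (not isolated), via pyrone dilithium dianion 7 (not isolated)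
Conditions: 4, CDI, THF, rt; 5 (3 equiv), LDA (6.2 equiv), THF/DMPU, −78 °C; add 6, −78 → −20 °C; aq. HCl
Reagents that add atoms: 1,1'-carbonyldiimidazole, O=C(n1ccnc1)n1ccnc1 (imidazolyl of 6 only); lithium diisopropylamide, CC(C)N([Li])C(C)C (Li of 7 only); no reagent atom stays in 8
Why: Claisen-type C-acylation of the C7 carbanion of the triacetic acid lactone dianion by an N-acylimidazole extends the masked polyketide chain, and the excess of cheap dianion absorbs the acidic protons of the product and of imidazole.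

**Step 3**
Reactants: 8 4-hydroxy-6-[12-(5-methylfuran-2-yl)-2-oxododecyl]-2H-pyran-2-one
Product: 10 2,4-dihydroxy-6-[10-(5-methylfuran-2-yl)decyl]benzoic acid, via triketo acid 9 (not isolated)
Conditions: 2 M KOH, H2O/THF, rt, Ar; then HCl to pH 2, 0 °C
Reagents that add atoms: potassium hydroxide, [K+].[OH-] (its O ends as a carboxyl O)
Why: Hydroxide opens the pyrone to the 3,5,7-triketo acid, whose C2 attacks the C7 ketone (intramolecular aldol condensation) and dehydration/enolisation gives the β-resorcylic acid, a biomimetic polyketide aromatisation; the furan is inert to base.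

**Step 4**
Reactants: 10 2,4-dihydroxy-6-[10-(5-methylfuran-2-yl)decyl]benzoic acid
Product: 11 methyl 2,4-dimethoxy-6-[10-(5-methylfuran-2-yl)decyl]benzoate
Conditions: MeI (5 equiv), K2CO3, DMF, rt → 40 °C
Reagents that add atoms: iodomethane, CI
Why: Williamson O-methylation of both phenoxides and the carboxylate, which also removes the decarboxylation-prone free resorcylic acid.

**Step 5**
Reactants: 11 methyl 2,4-dimethoxy-6-[10-(5-methylfuran-2-yl)decyl]benzoate
Product: 12 methyl 2,4-dimethoxy-6-(11,14-dioxopentadecyl)benzoate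
Conditions: AcOH/H2O (3:1), cat. H2SO4, 100 °C
Reagents that add atoms: water, O
Why: Acid-catalysed hydrolytic ring opening of the 2,5-dialkylfuran (reverse Paal–Knorr) releases the 1,4-diketone, while the 2,6-disubstituted methyl ester and the aryl ethers are inert and the ester prevents protodecarboxylation.

**Step 6**
Reactants: 12 methyl 2,4-dimethoxy-6-(11,14-dioxopentadecyl)benzoate
Product: 13 2,4-dimethoxy-6-(11,14-dioxopentadecyl)benzoic acid
Conditions: LiI (5 equiv), pyridine, reflux; aq. HCl
Reagents that add atoms: none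
Why: SN2 O-demethylation of the hindered ester by iodide at the methyl carbon avoids hydroxide, which cannot easily reach the shielded carbonyl and would cyclise the 1,4-diketone by aldol condensation.

**Step 7**
Reactants: 13 2,4-dimethoxy-6-(11,14-dioxopentadecyl)benzoic acid
Product: 14 CJ-13,015, (3S)-5,7-dimethoxy-3-(10,13-dioxotetradecyl)-2-benzofuran-1(3H)-one
Conditions: Cu(MeCN)4PF6 (10 mol %), tBu-BOX (12 mol %, enantiomer giving the (S)-lactone), NFSI (1.5 equiv), Li2CO3 (1 equiv), PhCl, rt
Reagents that add atoms: none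
Why: Proposed new method: Cu(I)/NFSI gives a Cu(II)-bound sulfonimidyl radical that abstracts the weakest, polarity-matched C–H bond (the benzylic CH2, not the ketone α-C–H), the benzylic radical is captured by the chiral Cu(II) carboxylate of the same molecule and C–O reductive elimination from the Cu(III) metallacycle closes the lactone with the tBu-BOX pocket selecting the radical face that gives (S); the closest known reaction types are Cu/BOX/NFSI radical-relay enantioselective benzylic C–H functionalisation, Cu/BOX enantioselective lactonisation of 2-vinylbenzoic acids by capture of a benzylic radical at Cu(II) carboxylate, and the asymmetric Kharasch–Sosnovsky acyloxylation.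

**Compound list**
1 | 2-methylfuran | Cc1ccco1 | starting material
2 | 11-bromoundecanoic acid | OC(=O)CCCCCCCCCCBr | starting material
3 | (5-methylfuran-2-yl)lithium | [Li]c1ccc(C)o1 | intermediate
4 | 11-(5-methylfuran-2-yl)undecanoic acid | Cc1ccc(CCCCCCCCCCC(=O)O)o1 | intermediate
5 | 4-hydroxy-6-methyl-2H-pyran-2-one (triacetic acid lactone) | Cc1cc(O)cc(=O)o1 | starting material
6 | 1-(1H-imidazol-1-yl)-11-(5-methylfuran-2-yl)undecan-1-one | Cc1ccc(CCCCCCCCCCC(=O)n2ccnc2)o1 | intermediate
7 | O4,C7-dilithio dianion of 4-hydroxy-6-methyl-2H-pyran-2-one | [Li]Cc1cc(O[Li])cc(=O)o1 | intermediate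
8 | 4-hydroxy-6-[12-(5-methylfuran-2-yl)-2-oxododecyl]-2H-pyran-2-one | Cc1ccc(CCCCCCCCCCC(=O)Cc2cc(O)cc(=O)o2)o1 | intermediate
9 | 17-(5-methylfuran-2-yl)-3,5,7-trioxoheptadecanoic acid (present as its potassium salt) | OC(=O)CC(=O)CC(=O)CC(=O)CCCCCCCCCCc1ccc(C)o1 | intermediate
10 | 2,4-dihydroxy-6-[10-(5-methylfuran-2-yl)decyl]benzoic acid | OC(=O)c1c(O)cc(O)cc1CCCCCCCCCCc1ccc(C)o1 | intermediate
11 | methyl 2,4-dimethoxy-6-[10-(5-methylfuran-2-yl)decyl]benzoate | COC(=O)c1c(OC)cc(OC)cc1CCCCCCCCCCc1ccc(C)o1 | intermediate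
12 | methyl 2,4-dimethoxy-6-(11,14-dioxopentadecyl)benzoate | COC(=O)c1c(OC)cc(OC)cc1CCCCCCCCCCC(=O)CCC(C)=O | intermediate
13 | 2,4-dimethoxy-6-(11,14-dioxopentadecyl)benzoic acid | OC(=O)c1c(OC)cc(OC)cc1CCCCCCCCCCC(=O)CCC(C)=O | intermediate
14 | CJ-13,015, (3S)-5,7-dimethoxy-3-(10,13-dioxotetradecyl)-2-benzofuran-1(3H)-one | COc1cc(OC)c2c(c1)[C@H](CCCCCCCCCC(=O)CCC(C)=O)OC2=O | target

**Summary**
Total step count: 7. Longest linear sequence: 7 steps (1/2 → 14).

**Steps most likely to fail**

Step 7 (unprecedented asymmetric C–H lactonisation). The risks are imidation of the electron-rich ring by NFSI, and low ee if a benzylic fluoride or cation forms and closes without the catalyst. The fallback sets out from ester 12 and comes back at 14. The benzylic CH2 of 12 is oxidised to the aryl ketone with NHPI/Co(OAc)2/O2 to give methyl 2,4-dimethoxy-6-(11,14-dioxopentadecanoyl)benzoate F1. Noyori–Ikariya transfer hydrogenation with RuCl(p-cymene)[(S,S)-TsDPEN] in HCO2H/Et3N reduces the aryl ketone in preference to the two dialkyl ketones. By the usual model this gives methyl 2-[(1S)-1-hydroxy-11,14-dioxopentadecyl]-4,6-dimethoxybenzoate F2, which lactonises spontaneously to 14. This path also bypasses step 6.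

Step 2 (acylation of the pyrone dianion; O-acylation and low conversion are possible). The fallback sets out from 4 and comes back at 11; it also covers a failure of step 3. Commercial 2,2,6-trimethyl-4H-1,3-dioxin-4-one is acetylated (LiHMDS, AcCl) to 2,2-dimethyl-6-(2-oxopropyl)-4H-1,3-dioxin-4-one F3. Its dianion (LDA, then Et2Zn) is acylated with imidazolide 6 from 4 to give 2,2-dimethyl-6-[14-(5-methylfuran-2-yl)-2,4-dioxotetradecyl]-4H-1,3-dioxin-4-one F4. Thermolysis in toluene/MeOH at 110 °C releases the acylketene, which methanol traps as methyl 17-(5-methylfuran-2-yl)-3,5,7-trioxoheptadecanoate F5. Cs2CO3 in MeOH, then AcOH, aromatises this to methyl 2,4-dihydroxy-6-[10-(5-methylfuran-2-yl)decyl]benzoate F6. MeI/K2CO3 converts F6 into 11.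

Step 6 (iodide demethylation next to a base- and heat-sensitive 1,4-diketone). The fallback sets out from 10 and comes back at 13, using a benzyl ester that is removed by hydrogenolysis. Acid 10 is benzylated selectively at the carboxylate (BnBr 1 equiv, KHCO3, DMF) to benzyl 2,4-dihydroxy-6-[10-(5-methylfuran-2-yl)decyl]benzoate F7. Methylation (MeI, K2CO3) gives benzyl 2,4-dimethoxy-6-[10-(5-methylfuran-2-yl)decyl]benzoate F8. Furan hydrolysis as in step 5 gives benzyl 2,4-dimethoxy-6-(11,14-dioxopentadecyl)benzoate F9. H2 over Pd/C in EtOAc then gives 13 under neutral conditions.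

**Further compounds**
F1 | step 7 | methyl 2,4-dimethoxy-6-(11,14-dioxopentadecanoyl)benzoate | COC(=O)c1c(OC)cc(OC)cc1C(=O)CCCCCCCCCC(=O)CCC(C)=O
F2 | step 7 | methyl 2-[(1S)-1-hydroxy-11,14-dioxopentadecyl]-4,6-dimethoxybenzoate | COC(=O)c1c(OC)cc(OC)cc1[C@@H](O)CCCCCCCCCC(=O)CCC(C)=O
F3 | step 2 | 2,2-dimethyl-6-(2-oxopropyl)-4H-1,3-dioxin-4-one | CC(=O)CC1=CC(=O)OC(C)(C)O1
F4 | step 2 | 2,2-dimethyl-6-[14-(5-methylfuran-2-yl)-2,4-dioxotetradecyl]-4H-1,3-dioxin-4-one | Cc1ccc(CCCCCCCCCCC(=O)CC(=O)CC2=CC(=O)OC(C)(C)O2)o1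
F5 | step 2 | methyl 17-(5-methylfuran-2-yl)-3,5,7-trioxoheptadecanoate | COC(=O)CC(=O)CC(=O)CC(=O)CCCCCCCCCCc1ccc(C)o1
F6 | step 2 | methyl 2,4-dihydroxy-6-[10-(5-methylfuran-2-yl)decyl]benzoate | COC(=O)c1c(O)cc(O)cc1CCCCCCCCCCc1ccc(C)o1
F7 | step 6 | benzyl 2,4-dihydroxy-6-[10-(5-methylfuran-2-yl)decyl]benzoate | O=C(OCc1ccccc1)c1c(O)cc(O)cc1CCCCCCCCCCc1ccc(C)o1
F8 | step 6 | benzyl 2,4-dimethoxy-6-[10-(5-methylfuran-2-yl)decyl]benzoate | O=C(OCc1ccccc1)c1c(OC)cc(OC)cc1CCCCCCCCCCc1ccc(C)o1
F9 | step 6 | benzyl 2,4-dimethoxy-6-(11,14-dioxopentadecyl)benzoate | O=C(OCc1ccccc1)c1c(OC)cc(OC)cc1CCCCCCCCCCC(=O)CCC(C)=O
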